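## Analysis of the target

Target 37 is a cis-fused bicyclo[4.4.0]decene, numbered here as a naphthalene: ring A is C1–C2–C3–C4–C4a–C8a with a C3=C4 alkene and a C3 methyl, and ring B is C4a–C5–C6–C7–C8–C8a. C1 carries an (E,E)-4-carboxybuta-1,3-dienyl chain, C2 an (E)-but-2-en-2-yl group, C8 a methyl and C7 a hydrogen sulfate. The six stereocentres C1, C2, C8a, C8, C7 and C4a form one contiguous array, and the C1 chain, the C2 butenyl group, the C8 methyl and the C7 oxygen all lie on the face that carries H4a and H8a (called α below). The sensitive groups are the secondary alkyl hydrogen sulfate (acid-labile and too polar to carry), the dienoic acid, and the doubly allylic C2–H between two trisubstituted alkenes. The difficulty is the all-cis arrangement of the C1 and C2 substituents and the fusion hydrogens, together with the two further centres C7 and C8 on the convex face of ring B. The strategy rests on reading the C7 oxygen next to the C8 methyl as a C7=C8 enol ether, which makes ring B the cyclohexene retron of a Diels–Alder reaction between a 2-oxygenated diene C6=C7–C8=C8a and an alkene C4a=C5. The C3-methyl C3=C4 alkene is in turn the reductive-transposition product of a C4 ketone flanked by a C3 exo-methylene, so that C4a=C5 becomes a vinyl ketone whose carbonyl lies in the tether. Both rings then arise in one intramolecular [4+2] reaction of an open chain whose only stereocentres are C1 and C2.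

## Retrosynthetic reasoning

**37 ⇒ 36 ⇒ 35.** The O–S bond at C7 and the ester C–O bond are cut first. A hydrogen sulfate cannot be carried through organometallic or oxidative steps, and the ethyl ester of 36 keeps the acid masked during sulfation. The forward steps are O-sulfation of the only free hydroxyl of 35 and a saponification that the sulfate monoester survives.

**35 ⇒ 33 + 34.** The C=C bond next to C1 is cut by a Horner–Wadsworth–Emmons disconnection. C1 then carries only a one-carbon arm for most of the route, which is why it travels as a CH2O–PMB group (33 ⇐ 32 ⇐ 31). The forward reaction has to give the (E,E)-diene without epimerising C1.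

**31 ⇒ 30 ⇒ 28 (through enolate 29).** The C7–H bond and the C8–CH3 bond are cut. The methyl is cut here because silyl enol ether 28 gives enolate 29 with fixed regiochemistry, and the cis-decalin then directs both the methyl electrophile and the hydride. C7 and C8 are thus set after the ring system exists.

**28 ⇒ 25 ⇒ 24.** The C3 methyl and the C3=C4 alkene are traced to allylic alcohol 25 and enone 24 by a reductive 1,3-transposition. This gives a C4 carbonyl to activate the dienophile. C3 is sp2 in 24, so there is no epimerisable centre next to the ketone on that side.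

**24 ⇒ 23.** The bonds C4a–C8a and C5–C6 are cut. This removes both rings and two stereocentres at once and leaves the acyclic 1,7,9-decatrien-3-one 23. The forward reaction must close cis and on one diene face.

**23 ⇒ 22 ⇒ 21 ⇒ 20.** The C4–C4a bond is cut (C-vinylation of the aldehyde of 21 to give 22), and the silyl dienol ether is traced to the methyl enone of 20. The diene is made before the vinyl addition so that it masks the methyl ketone, and the reactive divinyl ketone appears only in the last step before cyclisation.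

**20 ⇒ 19 ⇒ 18 ⇒ 17 + 16; 17 ⇐ 15 ⇐ 14.** The C8=C8a alkene is cut by a Wittig disconnection to aldehyde 17 and ylide 16. Aldehyde 17 comes from acid 14 by reduction to 15 and re-oxidation.

**14 ⇒ 11 (through 12).** The C1–C2 bond is cut by an Ireland–Claisen disconnection. This is the best place because one carbinol centre in 11 then sets C1, C2 and the (E)-geometry of the butenyl group together through a chair transition state.

**11 ⇒ 7 + 10; 7 ⇒ 3 + 6; 3 ⇒ 1; 6 ⇒ 5 ⇒ 4; 10 ⇒ 9 ⇒ 8.** The ester bond and the C2–C3 diene bond are cut last. This leads to the chiral-pool alkynol 1, bromoallyl alcohol 4 and diol 8.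

## Alternatives that were turned down

**Alternative 1:** The disconnection is at C1–C8a and C8–CH3. In the forward step a C1 malonate anion tethered to a ring-B cyclohexenone (A2) adds to C8a, and the C7 enolate formed is methylated at C8 in the same flask to give A1.
- For it: the enolate is regiodefined by the Michael step, the C3=C4 alkene and the butenyl group are already in place, and the C7 ketone arrives ready for reduction. After ring closure this route is shorter than the chosen one, which needs a transposition and a separate enolate step.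
- Against it: C1 emerges quaternary in A1. One ester must be excised, and the C1 configuration then depends on a protonation that has to place the remaining group cis to the C2 butenyl group, with no control element and probably against the thermodynamic preference. A2 also needs a Z-trisubstituted C3=C4 alkene and two stereocentres (C2, C4a) on either side of it that cannot be related in one step.
- Comparison: the chosen route makes C1 a tertiary CH from the start, sets it together with C2 from one carbinol centre, and closes both rings in one step.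

**Alternative 2:** The disconnection is at C1–C2. The silyl ketene acetal of the cis-fused lactone A4 (ring oxygen on C4, C4 bearing the dienyl group) would rearrange through a boat transition state to acid A3, with C4–O cleavage.
- For it: the rearrangement is stereospecific and fixes C1, C2 and the position of the C3=C4 alkene at once. A3 already has ring B complete and is few steps from the target. On C1/C2 control it is at least as strong as the chosen route, and it has no endo/exo or facial question.
- Against it: the difficulty moves into A4. Ring B with four stereocentres must be built first. The boat geometry requires the dienyl group on C4 to sit cis to the C4a–C5 bond, on the concave face of the bicyclic lactone, against the normal convex-face preference of any addition or reduction that would install it. The doubly allylic C4–O bond is prone to ionisation, and the sequence is linear.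
- Comparison: the chosen route reaches its precursor from three simple pieces and lets the cycloaddition create ring B.

**Alternative 3:** The disconnection is at C4a–C5 and C8–C8a. An intermolecular Diels–Alder reaction of the silyloxy thiopyran A6 with the quinone monoketal A7 under a chiral boron Lewis acid would give the sulfur-bridged adduct A5.
- For it: it is the shortest access to a cis-fused core, from two achiral partners, with the absolute configuration from a catalyst and the future C8 methyl locked by the sulfur bridge. On brevity to the bicycle it is stronger than the chosen route.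
- Against it: A5 has none of the carbon appendages. C1 is a ketal carbon that must become a stereodefined CH bearing the chain. The butenyl group must be added at C2 and the C3 methyl alkene restored. The C4 carbonyl must be removed with alkene placement. The reductive C–S cleavage must precede the introduction of every alkene it would reduce. That is well over a dozen steps after the cycloaddition, several of which set stereocentres.
- Comparison: the chosen route has every carbon substituent in place before the rings form, so only functional-group changes follow the key step.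

Key step: step 16

Assumption: the target is drawn as the free hydrogen sulfate and free carboxylic acid, so the last step ends with cold acidification; in practice the compound would be stored as a salt.
Convention: for bicyclic compounds, α on a locant means that the substituent at that locant (the hydrogen for 4a and 8a) lies on the face of H4a and H8a; rt = room temperature.

## Route

Step 1
Reactants: 1 (R)-but-3-yn-2-ol
Product: 3 (2R,3E)-4-iodo-3-methylbut-3-en-2-ol, via (E)-alkenyldimethylalane 2 (not isolated)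
Conditions: AlMe3 (3 equiv), Cp2ZrCl2 (0.25 equiv), CH2Cl2, 0 °C → rt; then I2, THF, −30 → 0 °C
Reagents that add atoms: trimethylaluminium, C[Al](C)C; iodine, II
Why: Zirconium-catalysed syn-carboalumination (Negishi) puts the methyl on the internal and aluminium on the terminal alkyne carbon; iodinolysis with retention gives the (E)-iodide, and the carbinol centre is untouched.

Step 2
Reactants: 4 2-bromoprop-2-en-1-ol
Product: 5 [(2-bromoprop-2-en-1-yl)oxy](tert-butyl)dimethylsilane
Conditions: TBSCl, imidazole, CH2Cl2, 0 °C → rt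
Reagents that add atoms: tert-butyldimethylsilyl chloride, CC(C)(C)[Si](C)(C)Cl
Why: Standard silylation of a primary alcohol.

Step 3
Reactants: 5 [(2-bromoprop-2-en-1-yl)oxy](tert-butyl)dimethylsilane
Product: 6 tert-butyldimethyl{[2-(4,4,5,5-tetramethyl-1,3,2-dioxaborolan-2-yl)prop-2-en-1-yl]oxy}silane
Conditions: B2pin2, PdCl2(PPh3)2 (3 mol %), PPh3, KOPh, PhMe, 50 °C
Reagents that add atoms: bis(pinacolato)diboron, CC1(C)OB(OC1(C)C)B1OC(C)(C)C(C)(C)O1
Why: Miyaura borylation of an alkenyl bromide (oxidative addition to zerovalent palladium, phenoxide-assisted boryl transfer, reductive elimination); this avoids lithiating a silyl ether that could undergo O-to-C silyl migration.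

Step 4
Reactants: 3 (2R,3E)-4-iodo-3-methylbut-3-en-2-ol; 6 tert-butyldimethyl{[2-(4,4,5,5-tetramethyl-1,3,2-dioxaborolan-2-yl)prop-2-en-1-yl]oxy}silane
Product: 7 (2R,3E)-5-{[(tert-butyldimethylsilyl)oxy]methyl}-3-methylhexa-3,5-dien-2-ol
Conditions: PdCl2(dppf) (5 mol %), K3PO4, THF/H2O, 45 °C
Reagents that add atoms: none
Why: Suzuki–Miyaura alkenyl–alkenyl coupling with retention of the (E)-iodide geometry; the free secondary alcohol and its stereocentre are not affected.

Step 5
Reactants: 8 propane-1,3-diol
Product: 9 3-[(4-methoxybenzyl)oxy]propan-1-ol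
Conditions: NaH (1 equiv), PMBCl, Bu4NI (cat.), THF, 0 °C → rt (8 in threefold excess)
Reagents that add atoms: 4-methoxybenzyl chloride, COc1ccc(CCl)cc1
Why: Williamson mono-etherification; the excess of diol suppresses the bis-ether.

Step 6
Reactants: 9 3-[(4-methoxybenzyl)oxy]propan-1-ol
Product: 10 3-[(4-methoxybenzyl)oxy]propanoic acid
Conditions: TEMPO (0.2 equiv), PhI(OAc)2 (2.2 equiv), MeCN/H2O, rt
Reagents that add atoms: water, O
Why: Oxoammonium oxidation of the primary alcohol through the aldehyde hydrate to the acid; the PMB ether is inert under these near-neutral conditions.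

Step 7
Reactants: 7 (2R,3E)-5-{[(tert-butyldimethylsilyl)oxy]methyl}-3-methylhexa-3,5-dien-2-ol; 10 3-[(4-methoxybenzyl)oxy]propanoic acid
Product: 11 (2R,3E)-5-{[(tert-butyldimethylsilyl)oxy]methyl}-3-methylhexa-3,5-dien-2-yl 3-[(4-methoxybenzyl)oxy]propanoate
Conditions: EDC·HCl, DMAP, CH2Cl2, 0 °C → rt
Reagents that add atoms: none
Why: Carbodiimide (Steglich-type) esterification; the C–O bond of the carbinol is not broken, so the (R) centre is kept.

Step 8
Reactants: 11 (2R,3E)-5-{[(tert-butyldimethylsilyl)oxy]methyl}-3-methylhexa-3,5-dien-2-yl 3-[(4-methoxybenzyl)oxy]propanoate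
Product: 14 (2S,3R)-3-[(E)-but-2-en-2-yl]-4-{[(tert-butyldimethylsilyl)oxy]methyl}-2-{[(4-methoxybenzyl)oxy]methyl}pent-4-enoic acid, via (Z)-silyl ketene acetal 12 (not isolated), via trimethylsilyl ester 13 (not isolated)
Conditions: LiN(i-Pr)2, Me3SiCl/Et3N, THF/DMPU, −78 °C; then → 40 °C; aqueous work-up at pH 4
Reagents that add atoms: none
Why: Ireland–Claisen rearrangement: in THF/DMPU the ester should give the enolate with the CH2OPMB arm cis to the metal-bound oxygen, trapped in situ as ketene acetal 12. The chair [3,3] transition state with the carbinol methyl equatorial transfers the (R) centre to both new centres (C1 and C2 of the later decalin) and gives the (E)-butenyl group. Low temperature and immediate silylation limit β-elimination of the benzylic alkoxide.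

Step 9
Reactants: 14 (2S,3R)-3-[(E)-but-2-en-2-yl]-4-{[(tert-butyldimethylsilyl)oxy]methyl}-2-{[(4-methoxybenzyl)oxy]methyl}pent-4-enoic acid
Product: 15 (2R,3R)-3-[(E)-but-2-en-2-yl]-4-{[(tert-butyldimethylsilyl)oxy]methyl}-2-{[(4-methoxybenzyl)oxy]methyl}pent-4-en-1-ol
Conditions: LiAlH4, Et2O, 0 °C
Reagents that add atoms: none
Why: Hydride reduction of the acid to the primary alcohol; alkenes, silyl ether and PMB ether are inert (the descriptor at C2 changes by priority only).

Step 10
Reactants: 15 (2R,3R)-3-[(E)-but-2-en-2-yl]-4-{[(tert-butyldimethylsilyl)oxy]methyl}-2-{[(4-methoxybenzyl)oxy]methyl}pent-4-en-1-ol; 16 1-(triphenyl-λ5-phosphanylidene)propan-2-one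
Product: 18 (3E,5S,6R)-6-[(E)-but-2-en-2-yl]-7-{[(tert-butyldimethylsilyl)oxy]methyl}-5-{[(4-methoxybenzyl)oxy]methyl}octa-3,7-dien-2-one, via aldehyde 17 (not isolated)
Conditions: Dess–Martin periodinane (DMP), NaHCO3, CH2Cl2, 0 °C → rt; then 16, PhMe, 60 °C
Reagents that add atoms: none
Why: Buffered periodinane oxidation gives the α-branched β-alkoxy aldehyde 17, which is used at once in a Wittig reaction with the stabilised ylide; neutral conditions protect the α centre, and the stabilised ylide gives the (E)-enone.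

Step 11
Reactants: 18 (3E,5S,6R)-6-[(E)-but-2-en-2-yl]-7-{[(tert-butyldimethylsilyl)oxy]methyl}-5-{[(4-methoxybenzyl)oxy]methyl}octa-3,7-dien-2-one
Product: 19 (3E,5S,6R)-6-[(E)-but-2-en-2-yl]-7-(hydroxymethyl)-5-{[(4-methoxybenzyl)oxy]methyl}octa-3,7-dien-2-one
Conditions: HF·pyridine, pyridine, THF, 0 °C → rt
Reagents that add atoms: none
Why: Buffered fluoride cleavage of a primary allylic silyl ether; enone and PMB ether are stable.

Step 12
Reactants: 19 (3E,5S,6R)-6-[(E)-but-2-en-2-yl]-7-(hydroxymethyl)-5-{[(4-methoxybenzyl)oxy]methyl}octa-3,7-dien-2-one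
Product: 20 (3R,4S,5E)-3-[(E)-but-2-en-2-yl]-4-{[(4-methoxybenzyl)oxy]methyl}-2-methylidene-7-oxooct-5-enal
Conditions: MnO2 (activated, excess), CH2Cl2, rt
Reagents that add atoms: none
Why: Neutral heterogeneous oxidation of the allylic alcohol to the 2-substituted acrolein; work-up is a filtration, which suits the reactive enal.

Step 13
Reactants: 20 (3R,4S,5E)-3-[(E)-but-2-en-2-yl]-4-{[(4-methoxybenzyl)oxy]methyl}-2-methylidene-7-oxooct-5-enal
Product: 21 (3R,4S,5E)-3-[(E)-but-2-en-2-yl]-7-[(tert-butyldimethylsilyl)oxy]-4-{[(4-methoxybenzyl)oxy]methyl}-2-methylideneocta-5,7-dienal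
Conditions: TBSOTf (1.1 equiv), Et3N (3 equiv), CH2Cl2, −78 → −40 °C
Reagents that add atoms: tert-butyldimethylsilyl trifluoromethanesulfonate, CC(C)(C)[Si](C)(C)OS(=O)(=O)C(F)(F)F
Why: Soft enolisation of the methyl enone gives the 2-silyloxydiene; the aldehyde has no α-hydrogen, and the amine is kept in excess so that no free silyl triflate remains to promote a Mukaiyama aldol reaction.

Step 14
Reactants: 21 (3R,4S,5E)-3-[(E)-but-2-en-2-yl]-7-[(tert-butyldimethylsilyl)oxy]-4-{[(4-methoxybenzyl)oxy]methyl}-2-methylideneocta-5,7-dienal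
Product: 22 (5R,6S,7E)-5-[(E)-but-2-en-2-yl]-9-[(tert-butyldimethylsilyl)oxy]-6-{[(4-methoxybenzyl)oxy]methyl}-4-methylidenedeca-1,7,9-trien-3-ol (both C3 epimers)
Conditions: CH2=CHMgBr, THF, −78 °C
Reagents that add atoms: vinylmagnesium bromide, C=C[Mg]Br
Why: Grignard 1,2-addition to the aldehyde; the methyl ketone is masked as the silyl dienol ether, and the new carbinol centre is removed in step 15.

Step 15
Reactants: 22 (5R,6S,7E)-5-[(E)-but-2-en-2-yl]-9-[(tert-butyldimethylsilyl)oxy]-6-{[(4-methoxybenzyl)oxy]methyl}-4-methylidenedeca-1,7,9-trien-3-ol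
Product: 23 (5R,6S,7E)-5-[(E)-but-2-en-2-yl]-9-[(tert-butyldimethylsilyl)oxy]-6-{[(4-methoxybenzyl)oxy]methyl}-4-methylidenedeca-1,7,9-trien-3-one
Conditions: DMP, pyridine, CH2Cl2, 0 °C; cold filtration through Et3N-deactivated silica
Reagents that add atoms: none
Why: Pyridine-buffered periodinane oxidation of the bis-allylic alcohol to the divinyl ketone; the buffer protects the silyl dienol ether, and 23 is kept cold and dilute because it should cyclise readily.

Step 16
Reactants: 23 (5R,6S,7E)-5-[(E)-but-2-en-2-yl]-9-[(tert-butyldimethylsilyl)oxy]-6-{[(4-methoxybenzyl)oxy]methyl}-4-methylidenedeca-1,7,9-trien-3-one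
Product: 24 2α-[(E)-but-2-en-2-yl]-7-[(tert-butyldimethylsilyl)oxy]-1α-{[(4-methoxybenzyl)oxy]methyl}-3-methylidene-1,2,3,4,4aα,5,6,8aα-octahydronaphthalen-4-one
Conditions: PhMe (0.005 M), BHT (cat.), base-washed glassware, rt → 80 °C
Reagents that add atoms: none
Why: The step is a thermal [4+2] cycloaddition, concerted but asynchronous, in which the electron-rich C6=C7(OSi)–C8=C8a diene adds suprafacially to the C4a=C5 vinyl ketone; the nucleophilic C6 terminus pairs with the electrophilic C5, which is also what the tether requires. The closest known reaction type is the intramolecular Diels–Alder reaction of 1,7,9-decatrien-3-ones, which cyclise at or a little above room temperature to cis-fused 1-decalones. Ring A closes through the C4a–C8a bond as a six-membered ring built from the four-atom tether C1–C2–C3–C4 and the two reacting termini; ring B is the cyclohexene of the cycloadduct, closed by C4a–C8a and C5–C6 together, and carries the C7=C8 silyl enol ether. C4a and C8a are created together, and their cis relationship follows from the endo position of the tether carbonyl under the diene, the usual preference of this tether. Their sense relative to C1 and C2 follows from the rotamer about C1–C8a in which C1–H lies in the diene plane toward C8–H (least allylic strain), the CH2OPMB arm is pseudo-equatorial and turned away from the dienophile, and the C2 butenyl group is pseudo-axial (relief of allylic strain against the C3 methylene) on the side of H8a; attack on the other diene face would push that butenyl group against the diene. The step therefore needs endo over exo closure and one diene face, and both are set by the substrate (carbonyl in the tether; C1 and C2 from step 8). High dilution, a radical inhibitor and acid-free glassware keep the vinyl ketone from oligomerising and the silyl dienol ether from hydrolysing, and the temperature stays far below that of a Cope rearrangement of the 1,5-diene units.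

Step 17
Reactants: 24 2α-[(E)-but-2-en-2-yl]-7-[(tert-butyldimethylsilyl)oxy]-1α-{[(4-methoxybenzyl)oxy]methyl}-3-methylidene-1,2,3,4,4aα,5,6,8aα-octahydronaphthalen-4-one
Product: 25 2α-[(E)-but-2-en-2-yl]-7-[(tert-butyldimethylsilyl)oxy]-1α-{[(4-methoxybenzyl)oxy]methyl}-3-methylidene-1,2,3,4,4aα,5,6,8aα-octahydronaphthalen-4-ol (C4 configuration not controlled)
Conditions: NaBH4, CeCl3·7H2O, MeOH/THF, −78 °C
Reagents that add atoms: none
Why: Luche 1,2-reduction of the exo-methylene ketone; the C4 configuration is of no consequence because C4 becomes sp2 in step 18, and the cold, brief conditions should spare the silyl enol ether and the C4a centre.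

Step 18
Reactants: 25 2α-[(E)-but-2-en-2-yl]-7-[(tert-butyldimethylsilyl)oxy]-1α-{[(4-methoxybenzyl)oxy]methyl}-3-methylidene-1,2,3,4,4aα,5,6,8aα-octahydronaphthalen-4-ol
Product: 28 2α-[(E)-but-2-en-2-yl]-7-[(tert-butyldimethylsilyl)oxy]-1α-{[(4-methoxybenzyl)oxy]methyl}-3-methyl-1,2,4aα,5,6,8aα-hexahydronaphthalene, via sulfonylhydrazine adduct 26 (not isolated), via allylic diazene 27 (not isolated)
Conditions: 2-nitrobenzenesulfonylhydrazide (NBSH), PPh3, DEAD, N-methylmorpholine, −30 °C → rt
Reagents that add atoms: none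
Why: Myers reductive 1,3-transposition: Mitsunobu displacement at C4 gives 26, loss of the arenesulfinic acid gives diazene 27, and its retro-ene loss of N2 delivers hydrogen to the methylene carbon, which forms the C3 methyl and the C3=C4 alkene. The amine solvent neutralises the sulfinic acid so that the silyl enol ether survives.

Step 19
Reactants: 28 2α-[(E)-but-2-en-2-yl]-7-[(tert-butyldimethylsilyl)oxy]-1α-{[(4-methoxybenzyl)oxy]methyl}-3-methyl-1,2,4aα,5,6,8aα-hexahydronaphthalene
Product: 30 2α-[(E)-but-2-en-2-yl]-1α-{[(4-methoxybenzyl)oxy]methyl}-3,8α-dimethyl-1,2,4aα,5,6,7,8,8aα-octahydronaphthalen-7-one, via lithium enolate 29 (not isolated)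
Conditions: MeLi, THF, 0 °C → rt; then MeI, DMPU, −78 → −20 °C
Reagents that add atoms: iodomethane, CI
Why: Methyllithium cleaves the Si–O bond and gives the C7 enolate with its double bond fixed toward C8 (regiospecific enolate alkylation). The electrophile should approach C8 anti to the C8a–C1 bond, on the convex face, through a chair-like transition state, which puts the methyl cis to H8a; the other face is blocked by ring A.

Step 20
Reactants: 30 2α-[(E)-but-2-en-2-yl]-1α-{[(4-methoxybenzyl)oxy]methyl}-3,8α-dimethyl-1,2,4aα,5,6,7,8,8aα-octahydronaphthalen-7-one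
Product: 31 2α-[(E)-but-2-en-2-yl]-1α-{[(4-methoxybenzyl)oxy]methyl}-3,8α-dimethyl-1,2,4aα,5,6,7,8,8aα-octahydronaphthalen-7α-ol
Conditions: LiBH(s-Bu)3, THF, −78 °C
Reagents that add atoms: none
Why: A bulky trialkylborohydride should attack the ring-B chair that has the C8 methyl equatorial along the equatorial trajectory, as with 2-methylcyclohexanone, and give the axial alcohol cis to the methyl (7α-OH).

Step 21
Reactants: 31 2α-[(E)-but-2-en-2-yl]-1α-{[(4-methoxybenzyl)oxy]methyl}-3,8α-dimethyl-1,2,4aα,5,6,7,8,8aα-octahydronaphthalen-7α-ol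
Product: 32 2α-[(E)-but-2-en-2-yl]-1α-(hydroxymethyl)-3,8α-dimethyl-1,2,4aα,5,6,7,8,8aα-octahydronaphthalen-7α-ol
Conditions: DDQ, CH2Cl2/pH 7 buffer, 0 °C
Reagents that add atoms: none
Why: Oxidative cleavage of the PMB ether through its oxocarbenium ion; low temperature and buffer keep the doubly allylic C2–H and the alkenes intact.

Step 22
Reactants: 32 2α-[(E)-but-2-en-2-yl]-1α-(hydroxymethyl)-3,8α-dimethyl-1,2,4aα,5,6,7,8,8aα-octahydronaphthalen-7α-ol
Product: 33 2α-[(E)-but-2-en-2-yl]-7α-hydroxy-3,8α-dimethyl-1,2,4aα,5,6,7,8,8aα-octahydronaphthalene-1α-carbaldehyde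
Conditions: TEMPO (cat.), PhI(OAc)2, CH2Cl2, rt
Reagents that add atoms: none
Why: Oxoammonium oxidation is selective for the primary alcohol over the hindered secondary C7 alcohol. The C7 oxygen and the C8a–C1 bond are trans on ring B, so the C7 hydroxyl cannot reach the new aldehyde and no lactol can form.

Step 23
Reactants: 33 2α-[(E)-but-2-en-2-yl]-7α-hydroxy-3,8α-dimethyl-1,2,4aα,5,6,7,8,8aα-octahydronaphthalene-1α-carbaldehyde; 34 triethyl (E)-4-phosphonocrotonate
Product: 35 ethyl (2E,4E)-5-{2α-[(E)-but-2-en-2-yl]-7α-hydroxy-3,8α-dimethyl-1,2,4aα,5,6,7,8,8aα-octahydronaphthalen-1α-yl}penta-2,4-dienoate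
Conditions: LiN(SiMe3)2 (slightly less than 1 equiv per 34), THF, −78 → 0 °C
Reagents that add atoms: none
Why: Horner–Wadsworth–Emmons olefination with the vinylogous phosphonate anion gives the (E,E)-dienoate; the weakly basic anion at low temperature should not epimerise C1 or deprotonate the free alcohol.

Step 24
Reactants: 35 ethyl (2E,4E)-5-{2α-[(E)-but-2-en-2-yl]-7α-hydroxy-3,8α-dimethyl-1,2,4aα,5,6,7,8,8aα-octahydronaphthalen-1α-yl}penta-2,4-dienoate
Product: 36 ethyl (2E,4E)-5-{2α-[(E)-but-2-en-2-yl]-3,8α-dimethyl-7α-(sulfooxy)-1,2,4aα,5,6,7,8,8aα-octahydronaphthalen-1α-yl}penta-2,4-dienoate (handled as its pyridinium salt)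
Conditions: SO3·pyridine, pyridine, rt → 40 °C
Reagents that add atoms: sulfur trioxide–pyridine complex, [O-]S(=O)(=O)[n+]1ccccc1
Why: O-sulfation of the only free hydroxyl with retention at C7; the dienoate ester is inert.

Step 25
Reactants: 36 ethyl (2E,4E)-5-{2α-[(E)-but-2-en-2-yl]-3,8α-dimethyl-7α-(sulfooxy)-1,2,4aα,5,6,7,8,8aα-octahydronaphthalen-1α-yl}penta-2,4-dienoate
Product: 37 (2E,4E)-5-{2α-[(E)-but-2-en-2-yl]-3,8α-dimethyl-7α-(sulfooxy)-1,2,4aα,5,6,7,8,8aα-octahydronaphthalen-1α-yl}penta-2,4-dienoic acid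
Conditions: LiOH, THF/MeOH/H2O, 0 °C → rt; then cold dilute HCl to pH 2, reversed-phase isolation
Reagents that add atoms: lithium hydroxide, [Li+].[OH-]
Why: Saponification of the ethyl ester; the sulfate monoester anion is inert to hydroxide, and brief cold acidification gives the free acid form.

## Compound list

1 | (R)-but-3-yn-2-ol | C[C@@H](O)C#C | starting material
2 | (E)-alkenyldimethylalane, dimethylaluminium alkoxide of (2R,3E)-4-(dimethylalumanyl)-3-methylbut-3-en-2-ol | C[C@@H](O[Al](C)C)/C(C)=C/[Al](C)C | intermediate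
3 | (2R,3E)-4-iodo-3-methylbut-3-en-2-ol | C[C@@H](O)/C(C)=C/I | intermediate
4 | 2-bromoprop-2-en-1-ol | OCC(Br)=C | starting material
5 | [(2-bromoprop-2-en-1-yl)oxy](tert-butyl)dimethylsilane | C=C(Br)CO[Si](C)(C)C(C)(C)C | intermediate
6 | tert-butyldimethyl{[2-(4,4,5,5-tetramethyl-1,3,2-dioxaborolan-2-yl)prop-2-en-1-yl]oxy}silane | CC(C)(C)[Si](C)(C)OCC(=C)B1OC(C)(C)C(C)(C)O1 | intermediate
7 | (2R,3E)-5-{[(tert-butyldimethylsilyl)oxy]methyl}-3-methylhexa-3,5-dien-2-ol | C[C@@H](O)/C(C)=C/C(=C)CO[Si](C)(C)C(C)(C)C | intermediate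
8 | propane-1,3-diol | OCCCO | starting material
9 | 3-[(4-methoxybenzyl)oxy]propan-1-ol | COc1ccc(COCCCO)cc1 | intermediate
10 | 3-[(4-methoxybenzyl)oxy]propanoic acid | COc1ccc(COCCC(=O)O)cc1 | intermediate
11 | (2R,3E)-5-{[(tert-butyldimethylsilyl)oxy]methyl}-3-methylhexa-3,5-dien-2-yl 3-[(4-methoxybenzyl)oxy]propanoate | C[C@@H](OC(=O)CCOCc1ccc(OC)cc1)/C(C)=C/C(=C)CO[Si](C)(C)C(C)(C)C | intermediate
12 | (Z)-trimethylsilyl ketene acetal of 11 (CH2OPMB cis to OSiMe3) | C[C@@H](O/C(O[Si](C)(C)C)=C/COCc1ccc(OC)cc1)/C(C)=C/C(=C)CO[Si](C)(C)C(C)(C)C | intermediate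
13 | trimethylsilyl ester of acid 14 | C/C=C(\C)[C@H](C(=C)CO[Si](C)(C)C(C)(C)C)[C@@H](COCc1ccc(OC)cc1)C(=O)O[Si](C)(C)C | intermediate
14 | (2S,3R)-3-[(E)-but-2-en-2-yl]-4-{[(tert-butyldimethylsilyl)oxy]methyl}-2-{[(4-methoxybenzyl)oxy]methyl}pent-4-enoic acid | C/C=C(\C)[C@H](C(=C)CO[Si](C)(C)C(C)(C)C)[C@@H](COCc1ccc(OC)cc1)C(=O)O | intermediate
15 | (2R,3R)-3-[(E)-but-2-en-2-yl]-4-{[(tert-butyldimethylsilyl)oxy]methyl}-2-{[(4-methoxybenzyl)oxy]methyl}pent-4-en-1-ol | C/C=C(\C)[C@H](C(=C)CO[Si](C)(C)C(C)(C)C)[C@@H](COCc1ccc(OC)cc1)CO | intermediate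
16 | 1-(triphenyl-λ5-phosphanylidene)propan-2-one | CC(=O)C=P(c1ccccc1)(c1ccccc1)c1ccccc1 | starting material
17 | (2S,3R)-3-[(E)-but-2-en-2-yl]-4-{[(tert-butyldimethylsilyl)oxy]methyl}-2-{[(4-methoxybenzyl)oxy]methyl}pent-4-enal | C/C=C(\C)[C@H](C(=C)CO[Si](C)(C)C(C)(C)C)[C@@H](COCc1ccc(OC)cc1)C=O | intermediate
18 | (3E,5S,6R)-6-[(E)-but-2-en-2-yl]-7-{[(tert-butyldimethylsilyl)oxy]methyl}-5-{[(4-methoxybenzyl)oxy]methyl}octa-3,7-dien-2-one | C/C=C(\C)[C@H](C(=C)CO[Si](C)(C)C(C)(C)C)[C@@H](COCc1ccc(OC)cc1)/C=C/C(C)=O | intermediate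
19 | (3E,5S,6R)-6-[(E)-but-2-en-2-yl]-7-(hydroxymethyl)-5-{[(4-methoxybenzyl)oxy]methyl}octa-3,7-dien-2-one | C/C=C(\C)[C@H](C(=C)CO)[C@@H](COCc1ccc(OC)cc1)/C=C/C(C)=O | intermediate
20 | (3R,4S,5E)-3-[(E)-but-2-en-2-yl]-4-{[(4-methoxybenzyl)oxy]methyl}-2-methylidene-7-oxooct-5-enal | C/C=C(\C)[C@H](C(=C)C=O)[C@@H](COCc1ccc(OC)cc1)/C=C/C(C)=O | intermediate
21 | (3R,4S,5E)-3-[(E)-but-2-en-2-yl]-7-[(tert-butyldimethylsilyl)oxy]-4-{[(4-methoxybenzyl)oxy]methyl}-2-methylideneocta-5,7-dienal | C/C=C(\C)[C@H](C(=C)C=O)[C@@H](COCc1ccc(OC)cc1)/C=C/C(O[Si](C)(C)C(C)(C)C)=C | intermediate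
22 | (5R,6S,7E)-5-[(E)-but-2-en-2-yl]-9-[(tert-butyldimethylsilyl)oxy]-6-{[(4-methoxybenzyl)oxy]methyl}-4-methylidenedeca-1,7,9-trien-3-ol, both C3 epimers | C/C=C(\C)[C@H](C(=C)C(O)C=C)[C@@H](COCc1ccc(OC)cc1)/C=C/C(O[Si](C)(C)C(C)(C)C)=C | intermediate
23 | (5R,6S,7E)-5-[(E)-but-2-en-2-yl]-9-[(tert-butyldimethylsilyl)oxy]-6-{[(4-methoxybenzyl)oxy]methyl}-4-methylidenedeca-1,7,9-trien-3-one | C/C=C(\C)[C@H](C(=C)C(=O)C=C)[C@@H](COCc1ccc(OC)cc1)/C=C/C(O[Si](C)(C)C(C)(C)C)=C | intermediate
24 | 2α-[(E)-but-2-en-2-yl]-7-[(tert-butyldimethylsilyl)oxy]-1α-{[(4-methoxybenzyl)oxy]methyl}-3-methylidene-1,2,3,4,4aα,5,6,8aα-octahydronaphthalen-4-one | C/C=C(\C)[C@@H]1C(=C)C(=O)[C@H]2CCC(O[Si](C)(C)C(C)(C)C)=C[C@H]2[C@@H]1COCc1ccc(OC)cc1 | intermediate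
25 | 2α-[(E)-but-2-en-2-yl]-7-[(tert-butyldimethylsilyl)oxy]-1α-{[(4-methoxybenzyl)oxy]methyl}-3-methylidene-1,2,3,4,4aα,5,6,8aα-octahydronaphthalen-4-ol, C4 not controlled | C/C=C(\C)[C@@H]1C(=C)C(O)[C@H]2CCC(O[Si](C)(C)C(C)(C)C)=C[C@H]2[C@@H]1COCc1ccc(OC)cc1 | intermediate
26 | N-(C4-alkyl)-N-(2-nitrobenzenesulfonyl)hydrazine from 25, C4 inverted relative to 25 | C/C=C(\C)[C@@H]1C(=C)C(N(N)S(=O)(=O)c3ccccc3[N+](=O)[O-])[C@H]2CCC(O[Si](C)(C)C(C)(C)C)=C[C@H]2[C@@H]1COCc1ccc(OC)cc1 | intermediate
27 | C4 allylic monoalkyl diazene | C/C=C(\C)[C@@H]1C(=C)C(N=N)[C@H]2CCC(O[Si](C)(C)C(C)(C)C)=C[C@H]2[C@@H]1COCc1ccc(OC)cc1 | intermediate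
28 | 2α-[(E)-but-2-en-2-yl]-7-[(tert-butyldimethylsilyl)oxy]-1α-{[(4-methoxybenzyl)oxy]methyl}-3-methyl-1,2,4aα,5,6,8aα-hexahydronaphthalene | C/C=C(\C)[C@@H]1C(C)=C[C@H]2CCC(O[Si](C)(C)C(C)(C)C)=C[C@H]2[C@@H]1COCc1ccc(OC)cc1 | intermediate
29 | lithium C7 enolate (C7=C8) of the ring system of 28 | C/C=C(\C)[C@@H]1C(C)=C[C@H]2CCC(O[Li])=C[C@H]2[C@@H]1COCc1ccc(OC)cc1 | intermediate
30 | 2α-[(E)-but-2-en-2-yl]-1α-{[(4-methoxybenzyl)oxy]methyl}-3,8α-dimethyl-1,2,4aα,5,6,7,8,8aα-octahydronaphthalen-7-one | C/C=C(\C)[C@@H]1C(C)=C[C@H]2CCC(=O)[C@H](C)[C@H]2[C@@H]1COCc1ccc(OC)cc1 | intermediate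
31 | 2α-[(E)-but-2-en-2-yl]-1α-{[(4-methoxybenzyl)oxy]methyl}-3,8α-dimethyl-1,2,4aα,5,6,7,8,8aα-octahydronaphthalen-7α-ol | C/C=C(\C)[C@@H]1C(C)=C[C@H]2CC[C@H](O)[C@H](C)[C@H]2[C@@H]1COCc1ccc(OC)cc1 | intermediate
32 | 2α-[(E)-but-2-en-2-yl]-1α-(hydroxymethyl)-3,8α-dimethyl-1,2,4aα,5,6,7,8,8aα-octahydronaphthalen-7α-ol | C/C=C(\C)[C@@H]1C(C)=C[C@H]2CC[C@H](O)[C@H](C)[C@H]2[C@@H]1CO | intermediate
33 | 2α-[(E)-but-2-en-2-yl]-7α-hydroxy-3,8α-dimethyl-1,2,4aα,5,6,7,8,8aα-octahydronaphthalene-1α-carbaldehyde | C/C=C(\C)[C@@H]1C(C)=C[C@H]2CC[C@H](O)[C@H](C)[C@H]2[C@@H]1C=O | intermediate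
34 | triethyl (E)-4-phosphonocrotonate | CCOC(=O)/C=C/CP(=O)(OCC)OCC | starting material
35 | ethyl (2E,4E)-5-{2α-[(E)-but-2-en-2-yl]-7α-hydroxy-3,8α-dimethyl-1,2,4aα,5,6,7,8,8aα-octahydronaphthalen-1α-yl}penta-2,4-dienoate | C/C=C(\C)[C@@H]1C(C)=C[C@H]2CC[C@H](O)[C@H](C)[C@H]2[C@@H]1/C=C/C=C/C(=O)OCC | intermediate
36 | ethyl (2E,4E)-5-{2α-[(E)-but-2-en-2-yl]-3,8α-dimethyl-7α-(sulfooxy)-1,2,4aα,5,6,7,8,8aα-octahydronaphthalen-1α-yl}penta-2,4-dienoate | C/C=C(\C)[C@@H]1C(C)=C[C@H]2CC[C@H](OS(=O)(=O)O)[C@H](C)[C@H]2[C@@H]1/C=C/C=C/C(=O)OCC | intermediate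
37 | (2E,4E)-5-{2α-[(E)-but-2-en-2-yl]-3,8α-dimethyl-7α-(sulfooxy)-1,2,4aα,5,6,7,8,8aα-octahydronaphthalen-1α-yl}penta-2,4-dienoic acid | C/C=C(\C)[C@@H]1C(C)=C[C@H]2CC[C@H](OS(=O)(=O)O)[C@H](C)[C@H]2[C@@H]1/C=C/C=C/C(=O)O | target

## Step count and least certain steps

Total: 25 steps. Longest linear sequence: 22 steps (steps 2, 3 and 4, then 7 to 25, from 4).

**Step 16 (key step).** The likely failures are competing exo closure to the trans-fused adduct, attack on the other diene face, oligomerisation of the vinyl ketone, and hydrolysis of the silyl dienol ether before cyclisation. The fallback replaces the neutral silyloxydiene by its lithium dienolate and closes the same two bonds as an anion-accelerated cycloaddition, formally a tandem Michael–Michael addition. It sets out from 20. CH2=CHMgBr with CeCl3 at −78 °C adds to the aldehyde in the presence of the less reactive methyl enone and gives the divinyl carbinol–enone F1. Buffered periodinane oxidation gives the bis-enone F2. LiN(SiMe3)2 at −78 °C removes a methyl proton to give the cross-conjugated lithium dienolate F3, a 2-oxidodiene far more electron-rich than the silyl ether. Bonding of its C6 terminus to C5 of the vinyl ketone and of C4a to C8a leaves the C7 lithium enolate F4. Trapping F4 with TBSCl returns to 24. The ring fusion is then set in a lithium-organised, strongly asynchronous closure at low temperature, with different stereo-determinants.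

**Step 8.** The likely failures are β-elimination of the benzylic alkoxide from the ester enolate before silylation, and erosion of enolate geometry, which would lower the C1/C2 diastereoselectivity. The fallback sets out from 11. DDQ removes the PMB group to give the 3-hydroxypropanoate F5. Two equivalents of LiN(i-Pr)2 form the chelated alkoxide–enolate dianion, which cannot eliminate and has its geometry fixed by chelation. On warming it rearranges to the hydroxy acid F6. Trimethylsilyldiazomethane gives the methyl ester F7, and 4-methoxybenzyl trichloroacetimidate with catalytic camphorsulfonic acid gives the PMB ether F8. LiAlH4 reduction of F8 comes back at 15.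

**Step 13.** The likely failure is Mukaiyama-type addition of the new silyl dienol ether to the silyl-activated enal, or amine addition to the enal. The fallback sets out from 19 and makes the diene before the aldehyde exists. Acetylation (Ac2O, pyridine) gives acetate F9. TBSOTf/Et3N gives the silyloxydiene acetate F10. i-Bu2AlH at −78 °C, which does not touch the silyl dienol ether, frees the allylic alcohol F11. MnO2 oxidation then comes back at 21.

**Step 18.** The likely failures are slow Mitsunobu displacement at the hindered C4, displacement at the methylene terminus instead (which would give the non-transposed alkene), and acid-promoted loss of the silyl enol ether. The fallback sets out from 24. Tosylhydrazide gives the tosylhydrazone F12. Catecholborane followed by NaOAc·3H2O at 65 °C reduces the C=N bond and releases the same type of allylic diazene, whose 1,5-hydrogen shift gives 28. This is the alkene-transposing reduction of an enone tosylhydrazone and needs no displacement at C4.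

**Step 19.** The likely failures are incomplete Si–O cleavage by methyllithium, and proton exchange between enolate and product that leads to over-methylation or methylation at C6. The fallback sets out from 28. Et2Zn/CH2I2 cyclopropanates the electron-rich silyl enol ether from the convex face to give the siloxycyclopropane F13. Bu4NF followed by NaOH in methanol opens the cyclopropanolate at the C7–CH2 bond, so the former methylene becomes the 8α-methyl of 30.

**Step 20.** The likely failure is hydride delivery from the face that gives the 7β-alcohol, if the ring-B chair with an axial C8 methyl is the one that reacts. The fallback sets out from 30. A small hydride (NaBH4, MeOH, −40 °C) is used to make the C7 epimer F14 deliberately. Mitsunobu inversion with 4-nitrobenzoic acid (PPh3, DIAD) gives the ester F15, and K2CO3 in methanol comes back at 31.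

## Further compounds

F1 | step 16 | (3E,5S,6R)-6-[(E)-but-2-en-2-yl]-8-hydroxy-5-{[(4-methoxybenzyl)oxy]methyl}-7-methylidenedeca-3,9-dien-2-one, both C8 epimers | C/C=C(\C)[C@H](C(=C)C(O)C=C)[C@@H](COCc1ccc(OC)cc1)/C=C/C(C)=O
F2 | step 16 | (3E,5S,6R)-6-[(E)-but-2-en-2-yl]-5-{[(4-methoxybenzyl)oxy]methyl}-7-methylidenedeca-3,9-diene-2,8-dione | C/C=C(\C)[C@H](C(=C)C(=O)C=C)[C@@H](COCc1ccc(OC)cc1)/C=C/C(C)=O
F3 | step 16 | cross-conjugated lithium dienolate of F2 at the methyl ketone | C/C=C(\C)[C@H](C(=C)C(=O)C=C)[C@@H](COCc1ccc(OC)cc1)/C=C/C(O[Li])=C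
F4 | step 16 | lithium C7 enolate (C7=C8) of the cis-fused C4 ketone, the lithium analogue of 24 | C/C=C(\C)[C@@H]1C(=C)C(=O)[C@H]2CCC(O[Li])=C[C@H]2[C@@H]1COCc1ccc(OC)cc1
F5 | step 8 | (2R,3E)-5-{[(tert-butyldimethylsilyl)oxy]methyl}-3-methylhexa-3,5-dien-2-yl 3-hydroxypropanoate | C[C@@H](OC(=O)CCO)/C(C)=C/C(=C)CO[Si](C)(C)C(C)(C)C
F6 | step 8 | 3-[(E)-but-2-en-2-yl]-4-{[(tert-butyldimethylsilyl)oxy]methyl}-2-(hydroxymethyl)pent-4-enoic acid, configured as 14 | C/C=C(\C)[C@H](C(=C)CO[Si](C)(C)C(C)(C)C)[C@@H](CO)C(=O)O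
F7 | step 8 | methyl ester of F6 | C/C=C(\C)[C@H](C(=C)CO[Si](C)(C)C(C)(C)C)[C@@H](CO)C(=O)OC
F8 | step 8 | methyl ester of 14 | C/C=C(\C)[C@H](C(=C)CO[Si](C)(C)C(C)(C)C)[C@@H](COCc1ccc(OC)cc1)C(=O)OC
F9 | step 13 | acetate of 19 | C/C=C(\C)[C@H](C(=C)COC(C)=O)[C@@H](COCc1ccc(OC)cc1)/C=C/C(C)=O
F10 | step 13 | 2-(tert-butyldimethylsilyl)oxydiene from F9, acetate retained | C/C=C(\C)[C@H](C(=C)COC(C)=O)[C@@H](COCc1ccc(OC)cc1)/C=C/C(O[Si](C)(C)C(C)(C)C)=C
F11 | step 13 | allylic alcohol corresponding to 21 | C/C=C(\C)[C@H](C(=C)CO)[C@@H](COCc1ccc(OC)cc1)/C=C/C(O[Si](C)(C)C(C)(C)C)=C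
F12 | step 18 | 4-methylbenzenesulfonylhydrazone of 24 | C/C=C(\C)[C@@H]1C(=C)C(=NNS(=O)(=O)c3ccc(C)cc3)[C@H]2CCC(O[Si](C)(C)C(C)(C)C)=C[C@H]2[C@@H]1COCc1ccc(OC)cc1
F13 | step 19 | siloxycyclopropane from 28, methylene bridging C7 and C8 on the α face | C/C=C(\C)[C@@H]1C(C)=C[C@H]2CC[C@]3(O[Si](C)(C)C(C)(C)C)C[C@@H]3[C@H]2[C@@H]1COCc1ccc(OC)cc1
F14 | step 20 | 7β-epimer of 31 | C/C=C(\C)[C@@H]1C(C)=C[C@H]2CC[C@@H](O)[C@H](C)[C@H]2[C@@H]1COCc1ccc(OC)cc1
F15 | step 20 | 4-nitrobenzoate of 31 | C/C=C(\C)[C@@H]1C(C)=C[C@H]2CC[C@H](OC(=O)c3ccc(cc3)[N+](=O)[O-])[C@H](C)[C@H]2[C@@H]1COCc1ccc(OC)cc1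
A1 | alternative 1 | cis-fused C7 ketone with 8-methyl and C1 bis(methoxycarbonyl) group | C/C=C(\C)[C@@H]1C(C)=C[C@H]2CCC(=O)[C@H](C)[C@H]2C1(C(=O)OC)C(=O)OC
A2 | alternative 1 | dimethyl 2-{(2Z)-1-[(E)-but-2-en-2-yl]-2-methyl-3-(4-oxocyclohex-2-en-1-yl)prop-2-en-1-yl}propanedioate, centres as in A1 | C/C=C(\C)[C@@H](C(C(=O)OC)C(=O)OC)/C(C)=C\[C@H]1CCC(=O)C=C1
A3 | alternative 2 | ring-A-closed C1 carboxylic acid with 7α-silyloxy and 8α-methyl | C/C=C(\C)[C@@H]1C(C)=C[C@H]2CC[C@H](O[Si](C)(C)C(C)(C)C)[C@H](C)[C@H]2[C@@H]1C(=O)O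
A4 | alternative 2 | cis-fused six-membered lactone, ring oxygen on C4, C4 bearing a (2E,4E)-4-methylhexa-2,4-dien-2-yl group cis to C5, 7α-silyloxy, 8α-methyl | C/C=C(\C)/C=C(\C)[C@@H]1OC(=O)C[C@@H]2[C@@H](C)[C@@H](O[Si](C)(C)C(C)(C)C)CC[C@H]12
A5 | alternative 3 | endo sulfur-bridged cis-fused adduct | C1=C(C)C(=O)[C@H]2[C@H]3C=C(O[Si](C)(C)C(C)(C)C)[C@H](CS3)[C@H]2C1(OC)OC
A6 | alternative 3 | 4-[(tert-butyldimethylsilyl)oxy]-2H-thiopyran | CC(C)(C)[Si](C)(C)OC1=CCSC=C1
A7 | alternative 3 | 4,4-dimethoxy-2-methylcyclohexa-2,5-dien-1-one | COC1(OC)C=CC(=O)C(C)=C1
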